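The chemist who charges the eta flask repeats the beta recipe, 0.800 M of Z with 0.00400 M of J, and wants to know what stands there at 320 h.

all flasks: J 0.00400 M
- beta: Z 0.800 M
- epsilon: Z 0.320 M
- alpha: Z 1.60 M
- eta: Z 0.800 M; time 320 h

- beta run (time / h: [L] / M): 19: 0.104; 37: 0.155; 56: 0.197; 74: 0.233; 93: 0.250; 110: 0.262; 130: 0.261
- epsilon run (time / h: [L] / M): 19: 0.052; 37: 0.107; 56: 0.122; 74: 0.111; 93: 0.114; 110: 0.118; 130: 0.114
- alpha run (time / h: [L] / M): 19: 0.134; 37: 0.242; 56: 0.329; 74: 0.374; 93: 0.392; 110: 0.428; 130: 0.433

(readings scatter by 0.008 M)

* the exponent of [Z] in the starting rate at the charge of the beta run (at the point where two percent of the Z have become L) (one fixed amount of L, the same in the runs compared)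
* L in the eta run at 320 h, as a share of the Z charged

- Overall: Z -> L, with J as catalyst.
- Constant volume, constant temperature.
- A reading of a species includes what of it is bound.
- An order is taken over about fifteen percent of the charge, up and down.

Turn the second question round: what would the beta readings have to show for the eta flask to turn its whole charge of Z into L? My own reckoning follows.

1. In the beta run, the mean of the last two readings of c(L), divided by the Z charged, is 32.7%. Call this the stopping share, which is a final yield on the charge.

2. Treat the answer as this share plus a correction, and test the largest correction the question allows. Full conversion needs a further 0.538 M of L after 130 h. Spread over the 190 h up to 320 h, that is a steady 0.00283 M/h.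

3. Between its last two readings, the beta run changes at −5.00 × 10⁻⁵ M/h, and the scatter of that slope is 5.66 × 10⁻⁴ M/h. The rate needed is 5.01 times that scatter, so the beta run shows no such rate.

4. This test speaks against full conversion and little else. One scatter of the slope, held over the 190 h, amounts to 0.107 M, or 13.4% of the Z charged, so a slow creep stays open. My figure for the eta flask is the stopping share, about 32.7%, with that wide margin.

5. The forecast says 35%, somewhat above my figure, and gives 0.6 for the order. It keeps open “a reversible approach to equilibrium near 36%”.

    J + Z ⇌ JZ, settled at all times (0.4620 /M)
    JZ + J → L + 2 J (6048 /M/h)
    Z → Oz (0.02063 /h)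
    J + Qi → Wa

The eta flask gives 33.1% of its charge at 320 h, which is 0.40 percentage points above the stopping share, and the order in Z at the beta charge is 0.51. The power-law fit over the runs, with best order 0.73, forecast 74.3% for the eta flask, far more than it gave. The same reckoning on the last two readings of the alpha run gives a stopping share of 26.9%, lower than that of the beta run, and in the alpha run L came to a quarter of the Z charged at 89.7 h.

Readings and results were computed with made-up constants, noise included.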